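## Analysis of the target

Mundulea flavanone B (14) is a flavanone, that is a chroman-4-one (rings A and C) carrying a 4-hydroxyphenyl group (ring B) on C2. C2 is the only stereocentre and has the S configuration, so the target itself poses no problem of relative configuration. C2 is benzylic, bound to the ring oxygen O1 and β to the C4 ketone, so base can open ring C by retro-oxa-Michael reaction to the achiral 2'-hydroxychalcone, and the free 4'-phenol makes this easier. Ring A is a fully differentiated phloroglucinol with O1 at C8a, a free hydroxyl at C5 hydrogen-bonded to the ketone, a methoxy group at C7 and a prenyl group at C8, which leaves C6 as the only ring CH. The prenyl olefin is sensitive to acid (hydration, cyclisation onto a neighbouring free phenol) and rules out hydrogenolytic deprotection. The difficulty is threefold: C2 must be made and kept as one enantiomer, the prenyl group must sit at C8 and not at C6, and three phenolic oxygens of ring A must be told apart. The strategy rests on ring C being a pyran fused to the electron-rich ring A with a benzylic C4: the unit O1–C8a–C4a–C4 is a latent ortho-quinone methide, and C2–C3 with ring B is a styrene.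

## Retrosynthetic reasoning

**14 from 13.** No skeletal bond is cut. The phenols at C5 and C4' are carried as triisopropylsilyl ethers in 13. Silyl ethers come off with buffered fluoride, which touches neither the prenyl olefin nor, as long as the medium stays non-basic, the C2 stereocentre. Their bulk is also used earlier to tell the two phenols of ring A apart.

**13 from 12 and 11.** The ketone is traced to the benzylic alcohol 12 and that to the benzylic methyl ether 11. No carbon–carbon bond is cut; only the oxidation level at C4 is adjusted. The gain is that C4 may enter as an sp3 carbon bearing an alkoxy group, which is what a cycloaddition of an alkoxy quinone methide delivers. The forward steps must ionise the very labile C4–O bond in dilute aqueous acid and oxidise the alcohol without acid. The C4 configuration is irrelevant because it is erased.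

**11 from 5 and 8 (through 9 and 10).** O1–C2 and C3–C4 are cut together. This removes ring C and the C2 stereocentre in one operation and gives two fragments of similar size, an aromatic aldehyde and a styrene. Any other pair of cuts (C4–C4a, C2–C3) leaves a chiral open-chain ether or alcohol to be made first. Forward, aldehyde 5 is converted through its acetal 9 into the methoxy quinone methide 10. The styrene 8 must add with its CH2 terminus to the methide carbon and its benzylic carbon to oxygen, under a chiral Brønsted acid that decides which face of 8 bonds to oxygen. Only the phenol next to the prenyl group is free in 5, so the heterodiene can form in one direction only and the prenyl group ends at C8.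

**5 from 4, 2, 1 and 3.** The silyl group of 5 is removed to give diphenol 4, in which the two hydroxyls differ only by the prenyl neighbour; a bulky silyl group should choose the unhindered one. The ring–prenyl bond of 4 is cut to give 2 and the allylic bromide 3. Because 2 is symmetric, its two free ring positions are equivalent and C-prenylation can give one constitution only. The methyl ether of 2 is removed to give 1, whose 4-hydroxyl is the only one not chelated to the formyl group.

**8 from 7 and 6.** The silyl ether of 8 is traced to phenol 7 and this to acetate 6. The silyl ether keeps the para oxygen a strong donor, so the styrene stays nucleophilic, and it prevents the phenol from trapping 10.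

## Alternatives that were turned down

Alternative 1: ring A is built last by a Diels–Alder reaction on a preformed chiral ring C. The disconnection cuts C8–C8a and C4a–C5. Forward, the bromopyranone (2S)-5-bromo-2-[4-(tert-butyldimethylsilyloxy)phenyl]-2,3-dihydro-4H-pyran-4-one A2 would react with the vinylketene acetal 1,3-dimethoxy-7-methyl-1-(trimethylsilyloxy)octa-1,3,6-triene A3. Loss of hydrogen bromide and of the silyl methyl ether would then aromatise the adduct to the 4'-silyl ether of the target, (2S)-2-[4-(tert-butyldimethylsilyloxy)phenyl]-5-hydroxy-7-methoxy-8-(3-methylbut-2-enyl)chroman-4-one A1.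
- For: the positions of the hydroxyl, methoxy and prenyl groups are written into A3, so no selective methylation, prenylation or silylation of a phloroglucinol is needed. The 5-hydroxyl appears free in A1, and A1 is one fluoride step from 14. The C2 centre of A2 can be set beforehand by a well-established catalytic asymmetric hetero-Diels–Alder reaction of an aryl aldehyde. On regiochemical security and on precedent for the stereocentre this route is stronger than the chosen one.
- Against: the C5=C6 bond of A2 is part of a vinylogous ester and is therefore electron-rich, a poor partner for an electron-rich diene. A3 carries an alkyl group on its reacting terminus, which slows the cycloaddition and makes the diene geometry an issue. In the cis-fused adduct the bromine and the C8a hydrogen are syn, so loss of hydrogen bromide is not a simple anti elimination. The forcing conditions needed on the way to A1 threaten the benzylic C2–O bond.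
- Comparison: ring A is made from acyclic material in several steps although it can be bought. The chosen route buys ring A, is convergent and short, and places its risk in one catalytic step.

Alternative 2: ring C is closed by Friedel–Crafts acylation. The disconnection cuts C4–C4a. Forward, the acid (3S)-3-(4-acetoxyphenyl)-3-[5-acetoxy-3-methoxy-2-(3-methylbut-2-enyl)phenoxy]propanoic acid A5 would be activated as its mixed trifluoroacetic anhydride and would acylate C4a. The product would be the diacetate of the target, (2S)-5-acetoxy-2-(4-acetoxyphenyl)-7-methoxy-8-(3-methylbut-2-enyl)chroman-4-one A4.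
- For: the closure of A5 to A4 is a classical reaction on an activated arene, only C4a is within reach, and the ketone arrives at the right oxidation level. On precedent for the ring-closing step and on the oxidation level at C4 this route is stronger than the chosen one.
- Against: the stereocentre of A5 must first be made as a benzylic aryl ether of a hindered ortho-prenyl phenol, and a Mitsunobu inversion at a para-oxygenated benzylic alcohol tends to ionise and lose configuration. A5 is a β-aryloxy acid and eliminates the phenol easily under base (ester hydrolysis) and under acid (the ring closure). The trifluoroacetic acid set free can add to the prenyl olefin. The acetoxy group ortho to C4a deactivates the position to be acylated. Removal of the two acetates from A4 again exposes the flavanone to basic solvolysis, which is where C2 is lost through the chalcone. The phenol component needs the same differentiation of ring A as aldehyde 5.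
- Comparison: the route to A4 is longer. The chosen strategy offers in exchange the C2–O bond and the ring formed together under catalyst control, without a separately built chiral ether.

Alternative 3: ring C is closed by carbenoid C–H insertion. The disconnection cuts C2–C3. Forward, the diazo ketone 2-diazo-1-[2-[4-(tert-butyldimethylsilyloxy)benzyloxy]-6-(tert-butyldimethylsilyloxy)-4-methoxy-3-(3-methylbut-2-enyl)phenyl]ethanone A7 would be decomposed by Rh2(PTTL)4, dirhodium tetrakis[N-phthaloyl-tert-leucinate] (enantiomer chosen for the required C2 configuration). The carbenoid at C3 would insert into the benzylic ether C–H and give the bis-silyl ether of the target, (2S)-5-(tert-butyldimethylsilyloxy)-2-[4-(tert-butyldimethylsilyloxy)phenyl]-7-methoxy-8-(3-methylbut-2-enyl)chroman-4-one A6.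
- For: ring C closes at the ketone oxidation level and C2 is set by the catalyst in the same step, so A6 needs only the final fluoride step and the two redox steps of the chosen route fall away. On that point this route is stronger.
- Against: in A7 the ether oxygen sits 1,5 to the carbenoid carbon, so formation of a five-membered oxonium ylide followed by a Stevens-type [1,2]-benzyl shift is expected to outrun insertion in the six-membered mode. A carbenoid with only an acyl substituent is unselective and gives modest enantiocontrol. The prenyl olefin and the electron-rich ring B are further carbenoid traps. A7 needs a hindered 2,6-dioxygenated benzoic acid, benzylation of a chelated phenol and a diazomethane homologation.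
- Comparison: the route to A6 is longer and its key step has a well-known competing pathway. The chosen strategy reaches the analogous silyl-protected flavanone 13 from two simple fragments.

Key step: step 6

Assumption: the sense of induction of the binaphthyl phosphoric acid in step 6 cannot be derived from the closest known reactions; the enantiomer of the acid is chosen so that the 2S series is formed.

Remark: compound 11 is drawn as the 2,4-cis adduct expected from an endo transition state; its C4 epimer would serve equally, because C4 becomes the carbonyl carbon in step 8.

## Route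

Step 1
Reactants: 1 2,4,6-trihydroxybenzaldehyde
Product: 2 2,6-dihydroxy-4-methoxybenzaldehyde
Conditions: Me2SO4 (1.0 equiv), K2CO3 (1.0 equiv), acetone, 0 °C → rt
Reagents that add atoms: dimethyl sulfate, COS(=O)(=O)OC
Why: Williamson O-methylation; the 4-hydroxyl is para to the formyl group and not chelated to it, so it is the most acidic and most exposed phenol and should be alkylated first by one equivalent of a hard methylating agent; 2-O-methyl and di-O-methyl by-products would be removed by chromatography.

Step 2
Reactants: 2 2,6-dihydroxy-4-methoxybenzaldehyde; 3 prenyl bromide (1-bromo-3-methylbut-2-ene)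
Product: 4 2,6-dihydroxy-4-methoxy-3-(3-methylbut-2-enyl)benzaldehyde
Conditions: 10% aq KOH, 0 °C → rt
Reagents that add atoms: none
Why: C-alkylation of an ambident phloroglucinol-type phenoxide in water, where solvation of the oxygens shifts attack to the ring carbon between O− and OMe; C3 and C5 of 2 are equivalent, so only one C-prenyl constitution can form, and O-prenyl and doubly prenylated material would be separated.

Step 3
Reactants: 4 2,6-dihydroxy-4-methoxy-3-(3-methylbut-2-enyl)benzaldehyde
Product: 5 2-hydroxy-4-methoxy-3-(3-methylbut-2-enyl)-6-(triisopropylsilyloxy)benzaldehyde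
Conditions: TIPSCl (1.05 equiv), imidazole, DMF, 0 °C → rt
Reagents that add atoms: triisopropylsilyl chloride, CC(C)[Si](Cl)(C(C)C)C(C)C
Why: Silylation of a phenol; the bulky silyl chloride should react at the hydroxyl flanked by hydrogen and not at the one buttressed by the prenyl group, and the remaining phenol is chelated to the aldehyde, which should stop a second silylation.

Step 4
Reactants: 6 4-acetoxystyrene
Product: 7 4-vinylphenol
Conditions: K2CO3 (0.1 equiv), MeOH, BHT (trace), 0 °C → rt
Reagents that add atoms: none
Why: Base-catalysed transesterification of an aryl acetate with methanol; the product is kept cold and in solution and used at once because it polymerises easily.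

Step 5
Reactants: 7 4-vinylphenol
Product: 8 4-(triisopropylsilyloxy)styrene
Conditions: TIPSCl, imidazole, DMF, 0 °C → rt
Reagents that add atoms: triisopropylsilyl chloride, CC(C)[Si](Cl)(C(C)C)C(C)C
Why: Standard silylation of an unhindered phenol; the silyl ether keeps the para oxygen a donor while removing the nucleophilic hydroxyl.

Step 6
Reactants: 5 2-hydroxy-4-methoxy-3-(3-methylbut-2-enyl)-6-(triisopropylsilyloxy)benzaldehyde; 8 4-(triisopropylsilyloxy)styrene
Product: 11 (2S,4S)-4,7-dimethoxy-8-(3-methylbut-2-enyl)-5-(triisopropylsilyloxy)-2-[4-(triisopropylsilyloxy)phenyl]chroman (2,4-cis), via dimethyl acetal 9 (not isolated), via methoxy ortho-quinone methide 10 (not isolated)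
Conditions: HC(OMe)3 (1.5 equiv), 3,3'-bis(2,4,6-triisopropylphenyl)-1,1'-binaphthyl-2,2'-diyl hydrogen phosphate (10 mol%, antipode that gives 2S), 5 Å MS, PhMe, −20 °C → rt
Reagents that add atoms: trimethyl orthoformate, COC(OC)OC
Why: Proposed new method: the acid and the orthoformate convert 5 into acetal 9, and loss of methanol gives 10 as a hydrogen-bonded ion pair with the chiral phosphate (its O-protonated form is the ortho-hydroxybenzyl oxocarbenium ion); the closest known reaction types are the acid-promoted three-component coupling of salicylaldehydes, orthoformates and styrenes to 2-aryl-4-alkoxychromans and the chiral phosphoric acid-catalysed [4+2] cycloadditions of ortho-quinone methides, and their combination on a styrene without a directing group is what is new. The CH2 terminus of 8, the nucleophilic end of a para-donor styrene, bonds to the methide carbon (C3–C4) and the quinone methide oxygen closes on the developing benzylic cation (O1–C2) in an asynchronous inverse-demand hetero-Diels–Alder reaction. Ring C is closed as a six-membered ring by the cycloaddition itself; in the stepwise limit this is a 6-exo capture of the benzylic cation by the phenol oxygen. C4 is set by the face of 10 that the phosphate pocket leaves open, and C2 by the endo placement of the aryl group relative to the methoxy group within the same ion pair, which should give the 2,4-cis adduct. Only C2 survives to the target, so the selectivity the step needs is the choice of the face of 8 that bonds to oxygen. The aryl group goes to C2 because of styrene polarity, and the 8-prenyl pattern follows because the only free phenol of 5 is the one next to the prenyl group. The conjugated para-silyloxystyrene is far more nucleophilic than the trisubstituted prenyl olefin, which should leave the latter untouched. The weak acid, the low temperature and the hydrogen bond of the phenol to the aldehyde should keep the prenyl group from cyclising onto the phenol before 10 forms.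

Step 7
Reactants: 11 (2S,4S)-4,7-dimethoxy-8-(3-methylbut-2-enyl)-5-(triisopropylsilyloxy)-2-[4-(triisopropylsilyloxy)phenyl]chroman
Product: 12 (2S)-7-methoxy-8-(3-methylbut-2-enyl)-5-(triisopropylsilyloxy)-2-[4-(triisopropylsilyloxy)phenyl]chroman-4-ol (both C4 epimers)
Conditions: 0.05 M aq HCl/THF (1:3), degassed, 0 °C → rt
Reagents that add atoms: water, O
Why: SN1 solvolysis of a benzylic methyl ether; the C4 cation is stabilised by O1, the 5-silyloxy and the 7-methoxy group, so dilute acid suffices and the large excess of water drives the exchange, while aryl silyl ethers, the prenyl group and C2 are not expected to be affected; both C4 epimers are carried on.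

Step 8
Reactants: 12 (2S)-7-methoxy-8-(3-methylbut-2-enyl)-5-(triisopropylsilyloxy)-2-[4-(triisopropylsilyloxy)phenyl]chroman-4-ol
Product: 13 (2S)-7-methoxy-8-(3-methylbut-2-enyl)-5-(triisopropylsilyloxy)-2-[4-(triisopropylsilyloxy)phenyl]chroman-4-one
Conditions: Dess–Martin periodinane, pyridine, CH2Cl2, 0 °C → rt
Reagents that add atoms: none
Why: Dess–Martin oxidation of a secondary benzylic alcohol; pyridine buffers the acetic acid so the acid-labile alcohol does not ionise, the olefin and silyl ethers are inert, and both C4 epimers converge on one ketone.

Step 9
Reactants: 13 (2S)-7-methoxy-8-(3-methylbut-2-enyl)-5-(triisopropylsilyloxy)-2-[4-(triisopropylsilyloxy)phenyl]chroman-4-one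
Product: 14 Mundulea flavanone B, (2S)-5-hydroxy-2-(4-hydroxyphenyl)-7-methoxy-8-(3-methylbut-2-enyl)chroman-4-one
Conditions: TBAF (2.5 equiv), AcOH (2.5 equiv), THF, 0 °C
Reagents that add atoms: none
Why: Fluoride cleavage of both aryl silyl ethers; acetic acid keeps the liberated phenols protonated, so neither retro-oxa-Michael opening to the chalcone nor quinone methide formation through a 4'-phenoxide should racemise C2.

## Compound list

1 | 2,4,6-trihydroxybenzaldehyde | O=Cc1c(O)cc(O)cc1O | starting material
2 | 2,6-dihydroxy-4-methoxybenzaldehyde | COc1cc(O)c(C=O)c(O)c1 | intermediate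
3 | prenyl bromide (1-bromo-3-methylbut-2-ene) | CC(C)=CCBr | starting material
4 | 2,6-dihydroxy-4-methoxy-3-(3-methylbut-2-enyl)benzaldehyde | COc1cc(O)c(C=O)c(O)c1CC=C(C)C | intermediate
5 | 2-hydroxy-4-methoxy-3-(3-methylbut-2-enyl)-6-(triisopropylsilyloxy)benzaldehyde | COc1cc(O[Si](C(C)C)(C(C)C)C(C)C)c(C=O)c(O)c1CC=C(C)C | intermediate
6 | 4-acetoxystyrene | CC(=O)Oc1ccc(C=C)cc1 | starting material
7 | 4-vinylphenol | C=Cc1ccc(O)cc1 | intermediate
8 | 4-(triisopropylsilyloxy)styrene | C=Cc1ccc(O[Si](C(C)C)(C(C)C)C(C)C)cc1 | intermediate
9 | 2-(dimethoxymethyl)-5-methoxy-6-(3-methylbut-2-enyl)-3-(triisopropylsilyloxy)phenol (formed in the flask, not isolated) | COc1cc(O[Si](C(C)C)(C(C)C)C(C)C)c(C(OC)OC)c(O)c1CC=C(C)C | intermediate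
10 | 3-methoxy-6-(methoxymethylidene)-2-(3-methylbut-2-enyl)-5-(triisopropylsilyloxy)cyclohexa-2,4-dien-1-one, exocyclic geometry not fixed (formed in the flask, not isolated) | COC=C1C(O[Si](C(C)C)(C(C)C)C(C)C)=CC(OC)=C(CC=C(C)C)C1=O | intermediate
11 | (2S,4S)-4,7-dimethoxy-8-(3-methylbut-2-enyl)-5-(triisopropylsilyloxy)-2-[4-(triisopropylsilyloxy)phenyl]chroman (2,4-cis) | COc1cc(O[Si](C(C)C)(C(C)C)C(C)C)c2c(c1CC=C(C)C)O[C@H](c1ccc(O[Si](C(C)C)(C(C)C)C(C)C)cc1)C[C@@H]2OC | intermediate
12 | (2S)-7-methoxy-8-(3-methylbut-2-enyl)-5-(triisopropylsilyloxy)-2-[4-(triisopropylsilyloxy)phenyl]chroman-4-ol, both C4 epimers | COc1cc(O[Si](C(C)C)(C(C)C)C(C)C)c2c(c1CC=C(C)C)O[C@H](c1ccc(O[Si](C(C)C)(C(C)C)C(C)C)cc1)CC2O | intermediate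
13 | (2S)-7-methoxy-8-(3-methylbut-2-enyl)-5-(triisopropylsilyloxy)-2-[4-(triisopropylsilyloxy)phenyl]chroman-4-one | COc1cc(O[Si](C(C)C)(C(C)C)C(C)C)c2c(c1CC=C(C)C)O[C@H](c1ccc(O[Si](C(C)C)(C(C)C)C(C)C)cc1)CC2=O | intermediate
14 | Mundulea flavanone B, (2S)-5-hydroxy-2-(4-hydroxyphenyl)-7-methoxy-8-(3-methylbut-2-enyl)chroman-4-one | COc1cc(O)c2c(c1CC=C(C)C)O[C@H](c1ccc(O)cc1)CC2=O | target

## Step count and least certain steps

Total: 9 steps. Longest linear sequence: 7 steps (steps 1, 2, 3, 6, 7, 8, 9).

**Step 6 (key step).** Three things may go wrong.
- Low reactivity: the quinone methide carries four oxygen donors and is a weak electrophile, so addition of the styrene may be slow. Acid-induced oligomerisation of the styrene or cyclisation of the prenyl group onto the free phenol may then take over.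
- Poor facial selectivity at C2: the addition may be stepwise through a long-lived para-silyloxybenzyl cation, so that ring closure escapes catalyst control. Leakage between endo and exo closure has the same effect, because the C4 centre that the catalyst sets directly is later erased.
- Reversible ionisation of the product at C4 under the acid.

Fallback, by known chemistry, from 5, returning to the route at 14. Addition of excess HC≡CMgBr (ethynylmagnesium bromide) in THF at 0 °C would give the racemic propargylic alcohol 2-(1-hydroxyprop-2-yn-1-yl)-5-methoxy-6-(3-methylbut-2-enyl)-3-(triisopropylsilyloxy)phenol F1. MnO2 in CH2Cl2 would oxidise it to the ynone 1-[2-hydroxy-4-methoxy-3-(3-methylbut-2-enyl)-6-(triisopropylsilyloxy)phenyl]prop-2-yn-1-one F2. Diethylamine in ethanol would cyclise F2, by conjugate addition of the amine and addition–elimination by the phenol, to the chromone 7-methoxy-8-(3-methylbut-2-enyl)-5-(triisopropylsilyloxy)-4H-chromen-4-one F3. Asymmetric 1,4-addition of commercial 4-(tert-butyldimethylsilyloxy)phenylboronic acid to F3 under monovalent rhodium catalysis would then give the flavanone (2S)-2-[4-(tert-butyldimethylsilyloxy)phenyl]-7-methoxy-8-(3-methylbut-2-enyl)-5-(triisopropylsilyloxy)chroman-4-one F4. The catalyst would be [Rh(OH)(cod)]2 with axially chiral 2,2'-bis[bis(3,4,5-trifluorophenyl)phosphino]-6,6'-dimethoxybiphenyl, the antipode chosen for the 2S series, in aqueous CH2Cl2 at rt. The conditions of step 9 would convert F4 into 14. The same regiochemical device, one free phenol next to the prenyl group, is kept.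

**Step 7.** Two processes may divert the C4 cation from taking up water.
- Loss of a proton from C3 gives the enol-ether-like flav-3-ene, which can disproportionate or be oxidised by air to the aromatic benzopyrylium cation, a sink.
- The cation may attack C6 of a second molecule and start self-condensation.

Fallback, from 11 directly to 13: oxidative cleavage of the electron-rich benzylic methyl ether with DDQ in CH2Cl2/pH 7 buffer at 0 °C. Hydride abstraction from C4, the position activated by both the 5,7-dioxygenated ring and the methoxy group, gives the C4 oxocarbenium ion. Water converts it through the hemiketal into the ketone, so step 8 is no longer needed. No new compound is formed on the way (F0).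

**Step 2.** O-Alkylation and double alkylation may outweigh mono-C-alkylation, so that conversion to 4 is low.

Fallback, from 2, returning at 5. Silylation of symmetric 2 (TIPSCl, imidazole, DMF) would give 2-hydroxy-4-methoxy-6-(triisopropylsilyloxy)benzaldehyde F5. O-Allylation of F5 with tert-butyl 2-methylbut-3-en-2-yl carbonate under zerovalent palladium catalysis (Pd(PPh3)4, THF, 0 °C → rt; Tsuji–Trost reaction at the substituted terminus) would give 4-methoxy-2-(2-methylbut-3-en-2-yloxy)-6-(triisopropylsilyloxy)benzaldehyde F6. Aromatic Claisen rearrangement of F6 in hot toluene would move the allyl unit to the only free ortho carbon and deliver 5. This also removes the regiochemical question of step 3, because the silyl group is put on at the symmetric stage.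

**Step 1.** Over-methylation and methylation at a 2-hydroxyl may erode the yield of 2.

Fallback, which replaces 1 by commercial 3,5-dihydroxyanisole F7 and returns at 2. Protection of F7 (MOMCl, i-Pr2NEt, CH2Cl2) would give 1-methoxy-3,5-bis(methoxymethoxy)benzene F8. Directed ortho-lithiation between the two acetal oxygens (n-BuLi, THF, 0 °C) and quenching with DMF would give 4-methoxy-2,6-bis(methoxymethoxy)benzaldehyde F9. Methanolic HCl would cleave both acetals of F9 and give 2.

## Further compounds

F1 | step 6 | 2-(1-hydroxyprop-2-yn-1-yl)-5-methoxy-6-(3-methylbut-2-enyl)-3-(triisopropylsilyloxy)phenol (racemic) | COc1cc(O[Si](C(C)C)(C(C)C)C(C)C)c(C(O)C#C)c(O)c1CC=C(C)C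
F2 | step 6 | 1-[2-hydroxy-4-methoxy-3-(3-methylbut-2-enyl)-6-(triisopropylsilyloxy)phenyl]prop-2-yn-1-one | COc1cc(O[Si](C(C)C)(C(C)C)C(C)C)c(C(=O)C#C)c(O)c1CC=C(C)C
F3 | step 6 | 7-methoxy-8-(3-methylbut-2-enyl)-5-(triisopropylsilyloxy)-4H-chromen-4-one | COc1cc(O[Si](C(C)C)(C(C)C)C(C)C)c2c(c1CC=C(C)C)OC=CC2=O
F4 | step 6 | (2S)-2-[4-(tert-butyldimethylsilyloxy)phenyl]-7-methoxy-8-(3-methylbut-2-enyl)-5-(triisopropylsilyloxy)chroman-4-one | COc1cc(O[Si](C(C)C)(C(C)C)C(C)C)c2c(c1CC=C(C)C)O[C@H](c1ccc(O[Si](C)(C)C(C)(C)C)cc1)CC2=O
F0 | step 7 | none | none
F5 | step 2 | 2-hydroxy-4-methoxy-6-(triisopropylsilyloxy)benzaldehyde | COc1cc(O)c(C=O)c(O[Si](C(C)C)(C(C)C)C(C)C)c1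
F6 | step 2 | 4-methoxy-2-(2-methylbut-3-en-2-yloxy)-6-(triisopropylsilyloxy)benzaldehyde | COc1cc(OC(C)(C)C=C)c(C=O)c(O[Si](C(C)C)(C(C)C)C(C)C)c1
F7 | step 1 | 3,5-dihydroxyanisole (5-methoxyresorcinol, commercial) | COc1cc(O)cc(O)c1
F8 | step 1 | 1-methoxy-3,5-bis(methoxymethoxy)benzene | COCOc1cc(OC)cc(OCOC)c1
F9 | step 1 | 4-methoxy-2,6-bis(methoxymethoxy)benzaldehyde | COCOc1cc(OC)cc(OCOC)c1C=O
A1 | alternative 1 | (2S)-2-[4-(tert-butyldimethylsilyloxy)phenyl]-5-hydroxy-7-methoxy-8-(3-methylbut-2-enyl)chroman-4-one, the 4'-O-(tert-butyldimethylsilyl) ether of Mundulea flavanone B | COc1cc(O)c2c(c1CC=C(C)C)O[C@H](c1ccc(O[Si](C)(C)C(C)(C)C)cc1)CC2=O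
A2 | alternative 1 | (2S)-5-bromo-2-[4-(tert-butyldimethylsilyloxy)phenyl]-2,3-dihydro-4H-pyran-4-one | O=C1C[C@@H](c2ccc(O[Si](C)(C)C(C)(C)C)cc2)OC=C1Br
A3 | alternative 1 | 1,3-dimethoxy-7-methyl-1-(trimethylsilyloxy)octa-1,3,6-triene | COC(O[Si](C)(C)C)=CC(OC)=CCC=C(C)C
A4 | alternative 2 | (2S)-5-acetoxy-2-(4-acetoxyphenyl)-7-methoxy-8-(3-methylbut-2-enyl)chroman-4-one, the 5,4'-di-O-acetate of Mundulea flavanone B | CC(=O)Oc1cc(OC)c(CC=C(C)C)c2c1C(=O)C[C@@H](c1ccc(OC(C)=O)cc1)O2
A5 | alternative 2 | (3S)-3-(4-acetoxyphenyl)-3-[5-acetoxy-3-methoxy-2-(3-methylbut-2-enyl)phenoxy]propanoic acid | CC(=O)Oc1cc(OC)c(CC=C(C)C)c(O[C@@H](CC(=O)O)c2ccc(OC(C)=O)cc2)c1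
A6 | alternative 3 | (2S)-5-(tert-butyldimethylsilyloxy)-2-[4-(tert-butyldimethylsilyloxy)phenyl]-7-methoxy-8-(3-methylbut-2-enyl)chroman-4-one, the 5,4'-bis-O-(tert-butyldimethylsilyl) ether of Mundulea flavanone B | COc1cc(O[Si](C)(C)C(C)(C)C)c2c(c1CC=C(C)C)O[C@H](c1ccc(O[Si](C)(C)C(C)(C)C)cc1)CC2=O
A7 | alternative 3 | 2-diazo-1-[2-[4-(tert-butyldimethylsilyloxy)benzyloxy]-6-(tert-butyldimethylsilyloxy)-4-methoxy-3-(3-methylbut-2-enyl)phenyl]ethanone | COc1cc(O[Si](C)(C)C(C)(C)C)c(C(=O)C=[N+]=[N-])c(OCc2ccc(O[Si](C)(C)C(C)(C)C)cc2)c1CC=C(C)C
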